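**Plan**

- Retrosynthesis: the four O–benzyl bonds are cut first, then the O1–C8a aryl ether bond of ring C, then C2–C3, and on ring A the C8a–Br, C4a–C4 and C5–O bonds.
- Enabling feature: O1 sits on C8a, directly beside the C4 acyl carbon. Ring A can therefore be carried as a 2-bromoaryl ketone with only four oxygens (O5, 6-OMe, O7, 8-OMe), and the enol of the C2 carbonyl delivers the fifth, O1.
- Forward, ring A: 2,6-dimethoxyphenol supplies O7 and the 6- and 8-methoxy groups; formylation/Baeyer–Villiger adds O5, C-acetylation forms C4a–C4, then benzylation and bromination at the future C8a.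
- Forward, assembly: ring B enters as the dibenzylated methyl 3,5-dihydroxy-4-methoxybenzoate; a Claisen condensation joins C2–C3, copper-catalysed O-arylation closes ring C last, and hydrogenolysis frees the four phenols.
- Stereochemistry: the target is achiral and has no stereocentre, so nothing has to be controlled.

Key step: step 9

Remark: flavone numbering (O1, C2 to C4, C4a, C5 to C8, C8a; ring B primed) is used for the future positions of all intermediates. Both starting materials are taken to be commercial. The carbonyl oxygen of the aldehyde made in step 2 is taken to come from water in the hydrolytic work-up.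

**Route**

Step 1
Reactants: 1 2,6-dimethoxyphenol
Product: 2 2,6-dimethoxyphenyl acetate
Conditions: Ac2O, pyridine, DMAP (cat.), CH2Cl2, 0 °C to rt
Reagents that add atoms: acetic anhydride, CC(=O)OC(C)=O
Why: DMAP-catalysed O-acetylation of the hindered phenol is routine, and the ester masks the future O7 and weakens its para-directing power so that the two methoxy groups govern the next substitution.

Step 2
Reactants: 2 2,6-dimethoxyphenyl acetate
Product: 4 3-formyl-2,6-dimethoxyphenyl acetate, via chloro ether 3 (not isolated)
Conditions: Cl2CHOMe, TiCl4, CH2Cl2, −10 to 0 °C; then ice-water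
Reagents that add atoms: dichloromethyl methyl ether, COC(Cl)Cl; water, O
Why: Rieche formylation, an electrophilic aromatic substitution, should occur at C3 of the acetate (ortho to one methoxy group and para to the other, the future C5), because the position para to the acetoxy group is meta to both methoxy donors, and the chloro ether is hydrolysed to the aldehyde on work-up.

Step 3
Reactants: 4 3-formyl-2,6-dimethoxyphenyl acetate
Product: 6 2,4-dimethoxybenzene-1,3-diol, via aryl formate 5 (not isolated)
Conditions: mCPBA, CH2Cl2, 0 °C to rt; aq. NaHCO3 wash; then HCl (cat.), MeOH, 40 °C, argon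
Reagents that add atoms: 3-chloroperoxybenzoic acid (mCPBA), OOC(=O)c1cccc(Cl)c1
Why: In this Baeyer–Villiger (Dakin-type) oxidation the aryl group, activated by ortho- and para-methoxy donors, migrates in the Criegee intermediate, and acid-catalysed methanolysis then removes the formate and the acetate together without exposing the oxidation-prone diol to base and air.

Step 4
Reactants: 6 2,4-dimethoxybenzene-1,3-diol
Product: 8 1-(2,4-dihydroxy-3,5-dimethoxyphenyl)ethanone, via difluoroboron chelate 7 (not isolated)
Conditions: AcOH, BF3·OEt2, 80 °C; then H2O, 60 °C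
Reagents that add atoms: acetic acid, CC(=O)O
Why: BF3-promoted Friedel–Crafts C-acetylation (Nencki type) should go to C6 of the diol, ortho to one hydroxyl and para to the other, since the only other free position is meta to both, and the ketone is held as its difluoroboron chelate, which blocks a second acylation and is hydrolysed in the warm aqueous work-up.

Step 5
Reactants: 8 1-(2,4-dihydroxy-3,5-dimethoxyphenyl)ethanone
Product: 9 1-[2,4-bis(benzyloxy)-3,5-dimethoxyphenyl]ethanone
Conditions: BnBr, K2CO3, DMF, 70 °C
Reagents that add atoms: benzyl bromide, BrCc1ccccc1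
Why: Williamson etherification of both phenols, the hydrogen-bonded 2-hydroxyl needing warm DMF, puts benzyl groups on the future O5 and O7 that tolerate base and copper and can leave together at the end.

Step 6
Reactants: 9 1-[2,4-bis(benzyloxy)-3,5-dimethoxyphenyl]ethanone
Product: 10 1-[2,4-bis(benzyloxy)-6-bromo-3,5-dimethoxyphenyl]ethanone
Conditions: NBS, MeCN, 0 °C to rt, dark
Reagents that add atoms: N-bromosuccinimide, O=C1CCC(=O)N1Br
Why: Electrophilic aromatic bromination with NBS in a polar, acid-free medium should take the single remaining ring hydrogen (ortho to the 5-methoxy and para to the 3-methoxy group, the future C8a), while the absence of acid keeps enolisation, and with it bromination of the acetyl group, slow.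

Step 7
Reactants: 11 methyl 3,5-dihydroxy-4-methoxybenzoate
Product: 12 methyl 3,5-bis(benzyloxy)-4-methoxybenzoate
Conditions: BnBr, K2CO3, DMF, 60 °C
Reagents that add atoms: benzyl bromide, BrCc1ccccc1
Why: Williamson etherification of the two equivalent phenols gives the ring B ester with the same protecting group as ring A.

Step 8
Reactants: 10 1-[2,4-bis(benzyloxy)-6-bromo-3,5-dimethoxyphenyl]ethanone; 12 methyl 3,5-bis(benzyloxy)-4-methoxybenzoate
Product: 13 1-[2,4-bis(benzyloxy)-6-bromo-3,5-dimethoxyphenyl]-3-[3,5-bis(benzyloxy)-4-methoxyphenyl]propane-1,3-dione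
Conditions: NaH, THF, 0 °C to reflux; then 1 M HCl, 0 °C
Reagents that add atoms: none
Why: In this crossed Claisen condensation the sodium enolate of the methyl ketone, whose own carbonyl is shielded by two ortho substituents, acylates the non-enolisable ester to form C2–C3, and irreversible deprotonation of the 1,3-diketone by excess hydride drives the equilibrium.

Step 9
Reactants: 13 1-[2,4-bis(benzyloxy)-6-bromo-3,5-dimethoxyphenyl]-3-[3,5-bis(benzyloxy)-4-methoxyphenyl]propane-1,3-dione
Product: 14 5,7-bis(benzyloxy)-2-[3,5-bis(benzyloxy)-4-methoxyphenyl]-6,8-dimethoxychromen-4-one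
Conditions: CuI (10 mol%), K2CO3, DMF, 110 °C, argon
Reagents that add atoms: none
Why: Carbonate converts the diketone into its potassium enolate, which chelates CuI as a β-diketonate and so places monovalent copper next to the C8a–Br bond; oxidative addition, assisted by the ortho C4 carbonyl, gives an aryl trivalent copper enolate held in a seven-membered cupracycle, and C–O reductive elimination forms O1–C8a and returns monovalent copper. The closest known reaction type is the copper-catalysed intramolecular Ullmann O-arylation of 1-(2-haloaryl)-1,3-diketones to flavones and chromones. Ring C closes as a six-membered ring by contraction of that cupracycle, the enol oxygen of the C2 carbonyl bonding to the sp2 carbon C8a as bromide leaves. No stereocentre is formed. The step needs O- rather than C-arylation and the correct oxygen as O1: C3 or the oxygen on C4 could only close a four-membered ring, and the C5 oxygen is capped as a benzyl ether so that no cyclodehydration through it can give the isomeric 5-bromoflavone. Dry, degassed DMF should hold back hydrodebromination and retro-Claisen cleavage.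

Step 10
Reactants: 14 5,7-bis(benzyloxy)-2-[3,5-bis(benzyloxy)-4-methoxyphenyl]-6,8-dimethoxychromen-4-one
Product: 15 5,7-dihydroxy-2-(3,5-dihydroxy-4-methoxyphenyl)-6,8-dimethoxychromen-4-one (CNP0185233.0)
Conditions: H2 (1 atm), Pd/C, THF/MeOH, rt
Reagents that add atoms: none
Why: Catalytic hydrogenolysis cleaves the four benzylic C–O bonds over Pd/C while the three methyl ethers and, at 1 atm and room temperature, the pyranone C2=C3 bond should be left alone, the reaction being stopped once debenzylation is complete.

**Compound list**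

1 | 2,6-dimethoxyphenol | COc1cccc(OC)c1O | starting material
2 | 2,6-dimethoxyphenyl acetate | COc1cccc(OC)c1OC(C)=O | intermediate
3 | 3-[chloro(methoxy)methyl]-2,6-dimethoxyphenyl acetate (racemic, not isolated) | COC(Cl)c1ccc(OC)c(OC(C)=O)c1OC | intermediate
4 | 3-formyl-2,6-dimethoxyphenyl acetate | COc1ccc(C=O)c(OC)c1OC(C)=O | intermediate
5 | 3-(formyloxy)-2,6-dimethoxyphenyl acetate (not isolated) | COc1ccc(OC=O)c(OC)c1OC(C)=O | intermediate
6 | 2,4-dimethoxybenzene-1,3-diol | COc1ccc(O)c(OC)c1O | intermediate
7 | difluoroboron chelate of 1-(2,4-dihydroxy-3,5-dimethoxyphenyl)ethanone, boron bound to the 2-phenolic and the carbonyl oxygen (not isolated) | CC1=[O+][B-](F)(F)Oc2c(OC)c(O)c(OC)cc12 | intermediate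
8 | 1-(2,4-dihydroxy-3,5-dimethoxyphenyl)ethanone | CC(=O)c1cc(OC)c(O)c(OC)c1O | intermediate
9 | 1-[2,4-bis(benzyloxy)-3,5-dimethoxyphenyl]ethanone | CC(=O)c1cc(OC)c(OCc2ccccc2)c(OC)c1OCc1ccccc1 | intermediate
10 | 1-[2,4-bis(benzyloxy)-6-bromo-3,5-dimethoxyphenyl]ethanone | CC(=O)c1c(Br)c(OC)c(OCc2ccccc2)c(OC)c1OCc1ccccc1 | intermediate
11 | methyl 3,5-dihydroxy-4-methoxybenzoate | COc1c(O)cc(C(=O)OC)cc1O | starting material
12 | methyl 3,5-bis(benzyloxy)-4-methoxybenzoate | COC(=O)c1cc(OCc2ccccc2)c(OC)c(OCc2ccccc2)c1 | intermediate
13 | 1-[2,4-bis(benzyloxy)-6-bromo-3,5-dimethoxyphenyl]-3-[3,5-bis(benzyloxy)-4-methoxyphenyl]propane-1,3-dione | COc1c(OCc2ccccc2)cc(C(=O)CC(=O)c2c(Br)c(OC)c(OCc3ccccc3)c(OC)c2OCc2ccccc2)cc1OCc1ccccc1 | intermediate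
14 | 5,7-bis(benzyloxy)-2-[3,5-bis(benzyloxy)-4-methoxyphenyl]-6,8-dimethoxychromen-4-one | COc1c(OCc2ccccc2)cc(-c2cc(=O)c3c(OCc4ccccc4)c(OC)c(OCc4ccccc4)c(OC)c3o2)cc1OCc1ccccc1 | intermediate
15 | 5,7-dihydroxy-2-(3,5-dihydroxy-4-methoxyphenyl)-6,8-dimethoxychromen-4-one | COc1c(O)cc(-c2cc(=O)c3c(O)c(OC)c(O)c(OC)c3o2)cc1O | target

**Count**

Total steps: 10. Longest linear sequence: 9 steps (steps 1 to 6, then 8, 9 and 10); step 7 is the one-step side branch for ring B.

**Steps most likely to fail**

Step 9. Oxidative addition of copper into a C–Br bond flanked by a methoxy group and the acyl group on an electron-rich ring may be slow, so that hydrodebromination or carbonate-induced retro-Claisen cleavage of the diketone outruns ring closure. The fallback sets out from 10 and installs the oxygen before the diketone is made. Palladium-catalysed hydroxylation of the aryl bromide (Pd2(dba)3, t-BuXPhos, KOH, 1,4-dioxane/H2O, 100 °C) should give 1-[2,4-bis(benzyloxy)-6-hydroxy-3,5-dimethoxyphenyl]ethanone F1. Crossed Claisen condensation of F1 with 12 (NaH in excess, THF, reflux, acidic work-up) should give 1-[2,4-bis(benzyloxy)-6-hydroxy-3,5-dimethoxyphenyl]-3-[3,5-bis(benzyloxy)-4-methoxyphenyl]propane-1,3-dione F2. Acid-catalysed cyclodehydration (TsOH cat., toluene, 80 °C) through its only free ortho-hydroxyl closes ring C, and the fallback comes back to the route at 14.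

Step 6. Halogenation may take place at the methyl group of the ketone through its enol, or stall at the crowded last ring position next to the deactivating acetyl group. The fallback sets out from 4 and brominates before any enolisable ketone is present.
- NBS in MeCN should brominate the position ortho and para to the two methoxy groups and meta to the formyl group, giving 3-bromo-5-formyl-2,6-dimethoxyphenyl acetate F3.
- Baeyer–Villiger oxidation with mCPBA leads to 3-bromo-5-(formyloxy)-2,6-dimethoxyphenyl acetate F4, and methanolysis with HCl (cat.) in MeOH to 5-bromo-2,4-dimethoxybenzene-1,3-diol F5.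
- Acetylation with AcOH and BF3·OEt2 at the one free ring position, ortho and para to the two hydroxyls, passes through the difluoroboron chelate of the bromo ketone F6 and after aqueous hydrolysis gives 1-(6-bromo-2,4-dihydroxy-3,5-dimethoxyphenyl)ethanone F7.
- Double benzylation (BnBr, K2CO3, DMF) brings the fallback back to the route at 10.

Step 8. Acyl transfer from the methyl ester to the enolate may remain incomplete, and long heating with hydride invites cleavage of the ester or of the product diketone by adventitious hydroxide. The fallback sets out from 12 and replaces the Claisen condensation by an aldol addition followed by oxidation. Reduction with LiAlH4 (THF, 0 °C) gives [3,5-bis(benzyloxy)-4-methoxyphenyl]methanol F8, and MnO2 (CH2Cl2, rt) oxidises it to 3,5-bis(benzyloxy)-4-methoxybenzaldehyde F9. Addition of the lithium enolate of 10 (LiN(i-Pr)2, THF, −78 °C) to F9 should give racemic 1-[2,4-bis(benzyloxy)-6-bromo-3,5-dimethoxyphenyl]-3-[3,5-bis(benzyloxy)-4-methoxyphenyl]-3-hydroxypropan-1-one F10. Dess–Martin periodinane (CH2Cl2, rt) oxidises the β-hydroxy ketone, and the fallback comes back to the route at 13.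

**Further compounds**

F1 | step 9 | 1-[2,4-bis(benzyloxy)-6-hydroxy-3,5-dimethoxyphenyl]ethanone | CC(=O)c1c(O)c(OC)c(OCc2ccccc2)c(OC)c1OCc1ccccc1
F2 | step 9 | 1-[2,4-bis(benzyloxy)-6-hydroxy-3,5-dimethoxyphenyl]-3-[3,5-bis(benzyloxy)-4-methoxyphenyl]propane-1,3-dione | COc1c(OCc2ccccc2)cc(C(=O)CC(=O)c2c(O)c(OC)c(OCc3ccccc3)c(OC)c2OCc2ccccc2)cc1OCc1ccccc1
F3 | step 6 | 3-bromo-5-formyl-2,6-dimethoxyphenyl acetate | COc1c(Br)cc(C=O)c(OC)c1OC(C)=O
F4 | step 6 | 3-bromo-5-(formyloxy)-2,6-dimethoxyphenyl acetate | COc1c(Br)cc(OC=O)c(OC)c1OC(C)=O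
F5 | step 6 | 5-bromo-2,4-dimethoxybenzene-1,3-diol | COc1c(Br)cc(O)c(OC)c1O
F6 | step 6 | difluoroboron chelate of 1-(6-bromo-2,4-dihydroxy-3,5-dimethoxyphenyl)ethanone | CC1=[O+][B-](F)(F)Oc2c(OC)c(O)c(OC)c(Br)c12
F7 | step 6 | 1-(6-bromo-2,4-dihydroxy-3,5-dimethoxyphenyl)ethanone | CC(=O)c1c(Br)c(OC)c(O)c(OC)c1O
F8 | step 8 | [3,5-bis(benzyloxy)-4-methoxyphenyl]methanol | COc1c(OCc2ccccc2)cc(CO)cc1OCc1ccccc1
F9 | step 8 | 3,5-bis(benzyloxy)-4-methoxybenzaldehyde | COc1c(OCc2ccccc2)cc(C=O)cc1OCc1ccccc1
F10 | step 8 | 1-[2,4-bis(benzyloxy)-6-bromo-3,5-dimethoxyphenyl]-3-[3,5-bis(benzyloxy)-4-methoxyphenyl]-3-hydroxypropan-1-one (racemic) | COc1c(OCc2ccccc2)cc(C(O)CC(=O)c2c(Br)c(OC)c(OCc3ccccc3)c(OC)c2OCc2ccccc2)cc1OCc1ccccc1
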